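**Strategy**

Everything rests on disconnecting ring B at C3'–C4'. Its six carbons are preformed, in order, in a 2-pyranone: the lactone carbonyl is C4', C3 (CH3) is C5', C4 (OCH3) is C6', C5 (carrying the ring A benzyl group) is C1', C6 is C2', and the CH2 of a 6-(2-oxopentyl) chain is C3'. In one operation Mg(OMe)2 opens the lactone and the diketone carbanion closes onto the ester, giving hexasubstituted ring B with its butanoyl group and single methyl ether in place. The precursor comes from Suzuki coupling of a ring A benzylboronate with a 5-bromopyranone and side-chain acylation; hydrogenolysis and C-pentanoylation of ring A finish the route.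

Key step: step 8

Remark: 4-hydroxy-3,6-dimethyl-2H-pyran-2-one (8), the C3-methyl homologue of triacetic acid lactone, is taken as a purchased compound.
Remark: primed locants are those of ring B in the target, unprimed C2–C6 are pyranone locants, and the target has no stereocentre.

**Route**

Step 1
Reactants: 1 2,4,6-trihydroxytoluene
Product: 2 2,4,6-tris(benzyloxy)toluene
Conditions: BnBr (3.3 equiv), K2CO3, DMF, rt to 50 °C
Reagents that add atoms: benzyl bromide, BrCc1ccccc1
Why: Threefold Williamson etherification, in which the potassium phenoxide in a polar aprotic solvent should favour O- over C-benzylation, with any C-benzylated material removed on purification.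

Step 2
Reactants: 2 2,4,6-tris(benzyloxy)toluene
Product: 3 1,3,5-tris(benzyloxy)-2-bromo-4-methylbenzene
Conditions: NBS (1.0 equiv), CH2Cl2/MeCN, −20 to 0 °C, dark
Reagents that add atoms: N-bromosuccinimide, O=C1CCC(=O)N1Br
Why: Electrophilic aromatic bromination of a trialkoxyarene whose two free ring positions are equivalent, so one equivalent of NBS at low temperature should give a single monobromide.

Step 3
Reactants: 3 1,3,5-tris(benzyloxy)-2-bromo-4-methylbenzene; 4 2-(chloromethyl)-4,4,5,5-tetramethyl-1,3,2-dioxaborolane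
Product: 7 2-[[2,4,6-tris(benzyloxy)-3-methylphenyl]methyl]-4,4,5,5-tetramethyl-1,3,2-dioxaborolane, via aryllithium 5 (not isolated), via lithium boronate complex 6 (not isolated)
Conditions: n-BuLi, THF, −78 °C; then 4, −78 °C to rt
Reagents that add atoms: none
Why: Bromine–lithium exchange at −78 °C should outrun deprotonation of the benzyl ethers, and the aryllithium adds to boron to give an ate complex whose 1,2-aryl shift expels chloride (Matteson homologation), so the labile 2,4,6-trialkoxybenzyl halide is never needed.

Step 4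
Reactants: 8 4-hydroxy-3,6-dimethyl-2H-pyran-2-one
Product: 9 4-methoxy-3,6-dimethyl-2H-pyran-2-one
Conditions: Me2SO4, K2CO3, acetone, reflux
Reagents that add atoms: dimethyl sulfate, COS(=O)(=O)OC
Why: O-methylation of the vinylogous acid with dimethyl sulfate and K2CO3 is the standard alkylation that should give the 4-methoxy-2-pyranone and not the isomeric 2-methoxy-4-pyranone.

Step 5
Reactants: 9 4-methoxy-3,6-dimethyl-2H-pyran-2-one
Product: 10 5-bromo-4-methoxy-3,6-dimethyl-2H-pyran-2-one
Conditions: Br2, NaOAc, AcOH, rt, dark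
Reagents that add atoms: bromine, BrBr
Why: Electrophilic bromination (addition–elimination) at C5, the only unsubstituted ring carbon and the β-carbon of the O1–C6=C5 enol ester, under buffered ionic conditions that should leave the C6 methyl group untouched.

Step 6
Reactants: 10 5-bromo-4-methoxy-3,6-dimethyl-2H-pyran-2-one; 7 2-[[2,4,6-tris(benzyloxy)-3-methylphenyl]methyl]-4,4,5,5-tetramethyl-1,3,2-dioxaborolane
Product: 11 4-methoxy-3,6-dimethyl-5-[[2,4,6-tris(benzyloxy)-3-methylphenyl]methyl]-2H-pyran-2-one
Conditions: Pd(OAc)2 (5 mol%), SPhos, K3PO4, toluene/H2O, 90 °C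
Reagents that add atoms: none
Why: sp2–sp3 Suzuki–Miyaura coupling of an alkenyl-type bromide with a benzylboronic ester, for which a bulky electron-rich biarylphosphine is chosen because both partners are doubly ortho-substituted, while the 4-methoxy-2-pyranone should tolerate aqueous phosphate.

Step 7
Reactants: 11 4-methoxy-3,6-dimethyl-5-[[2,4,6-tris(benzyloxy)-3-methylphenyl]methyl]-2H-pyran-2-one; 12 N-methoxy-N-methylbutanamide
Product: 14 4-methoxy-3-methyl-6-(2-oxopentyl)-5-[[2,4,6-tris(benzyloxy)-3-methylphenyl]methyl]-2H-pyran-2-one, via lithiated pyranone 13 (not isolated)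
Conditions: LiN(iPr)2 (1.05 equiv), THF, −78 °C; then 12, −78 to −20 °C; aq NH4Cl
Reagents that add atoms: none
Why: The C6 methyl is the only position whose anion is conjugated with the lactone carbonyl, so lateral (vinylogous) lithiation should be selective, and acylation by the N-methoxy-N-methylamide (Weinreb ketone synthesis) releases the ketone only on work-up, so one equivalent of base suffices and double acylation is avoided.

Step 8
Reactants: 14 4-methoxy-3-methyl-6-(2-oxopentyl)-5-[[2,4,6-tris(benzyloxy)-3-methylphenyl]methyl]-2H-pyran-2-one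
Product: 16 1-[2,6-dihydroxy-4-methoxy-3-methyl-5-[[2,4,6-tris(benzyloxy)-3-methylphenyl]methyl]phenyl]butan-1-one, via ring-opened keto ester 15 (not isolated)
Conditions: Mg(OMe)2 (4 equiv), MeOH, reflux; then 1 M HCl
Reagents that add atoms: none
Why: Methoxide adds to the lactone carbonyl (pyranone C2) and the ring opens to the magnesium enolate of keto ester 15, whose enol ether double bond keeps the geometry imposed by the former ring, (2E) by the CIP rules, so that the ester carbon and the diketone arm stay cis. The magnesium-chelated carbanion of the CH2 between the two ketones (future C3') then attacks the ester carbonyl (future C4') in an intramolecular Claisen (Dieckmann-type) condensation, a 6-exo-trig closure of ring B that forms the C3'–C4' bond, after which loss of methoxide and two enolizations give the arene. The closest known reaction type is the base-induced recyclization of 6-(2-oxoalkyl)-4-oxygenated 2-pyranones, which are masked 3,5,7-triketo esters, to acylphloroglucinols. No stereocentre is created, and the transient one at C1' of 15 is erased on aromatization. The step needs C-acylation to win over relactonization and over O-cyclization of a diketone oxygen onto the methoxy-bearing carbon: the magnesium chelate favours the carbon nucleophile, relactonization is reversible whereas aromatization is not, an aldol-type closure is impossible because C5' is an enol ether carbon and not a nucleophile, and methoxide in methanol matches both the ester and the enol ether so that any exchange is degenerate. The enol methyl ether is never hydrolysed and ends as the lone C6' OCH3, with the butanoyl group, the C5' methyl and the bridge already in position.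

Step 9
Reactants: 16 1-[2,6-dihydroxy-4-methoxy-3-methyl-5-[[2,4,6-tris(benzyloxy)-3-methylphenyl]methyl]phenyl]butan-1-one
Product: 17 1-[2,6-dihydroxy-4-methoxy-3-methyl-5-[(2,4,6-trihydroxy-3-methylphenyl)methyl]phenyl]butan-1-one
Conditions: H2 (1 atm), 10% Pd/C, EtOAc/MeOH, rt
Reagents that add atoms: none
Why: Hydrogenolysis of the three aryl benzyl ethers under neutral conditions, which should leave the hydrogen-bonded aryl ketone, the methyl ether and the diarylmethane bridge untouched.

Step 10
Reactants: 17 1-[2,6-dihydroxy-4-methoxy-3-methyl-5-[(2,4,6-trihydroxy-3-methylphenyl)methyl]phenyl]butan-1-one; 18 pentanoic acid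
Product: 19 1-[3-[(3-butanoyl-2,4-dihydroxy-6-methoxy-5-methylphenyl)methyl]-2,4,6-trihydroxy-5-methylphenyl]pentan-1-one (CNP0210501.0)
Conditions: BF3·OEt2, 60 °C, argon; then H2O/MeOH, 50 °C
Reagents that add atoms: none
Why: Friedel–Crafts C-acylation of a phloroglucinol by a carboxylic acid in BF3·OEt2, where ring A has a single free carbon (C1) between two hydroxyls and ring B is fully substituted, so only one C-acyl product is possible and the aqueous work-up should cleave the boron chelates.

**Compound list**

1 | 2,4,6-trihydroxytoluene | Cc1c(O)cc(O)cc1O | starting material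
2 | 2,4,6-tris(benzyloxy)toluene | Cc1c(OCc2ccccc2)cc(OCc2ccccc2)cc1OCc1ccccc1 | intermediate
3 | 1,3,5-tris(benzyloxy)-2-bromo-4-methylbenzene | Cc1c(OCc2ccccc2)cc(OCc2ccccc2)c(Br)c1OCc1ccccc1 | intermediate
4 | 2-(chloromethyl)-4,4,5,5-tetramethyl-1,3,2-dioxaborolane | ClCB1OC(C)(C)C(C)(C)O1 | starting material
5 | [2,4,6-tris(benzyloxy)-3-methylphenyl]lithium (not isolated) | [Li]c1c(OCc2ccccc2)cc(OCc2ccccc2)c(C)c1OCc1ccccc1 | intermediate
6 | lithium (chloromethyl)[2,4,6-tris(benzyloxy)-3-methylphenyl]pinacolatoborate (not isolated) | [Li+].ClC[B-]1(c2c(OCc3ccccc3)cc(OCc3ccccc3)c(C)c2OCc2ccccc2)OC(C)(C)C(C)(C)O1 | intermediate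
7 | 2-[[2,4,6-tris(benzyloxy)-3-methylphenyl]methyl]-4,4,5,5-tetramethyl-1,3,2-dioxaborolane | Cc1c(OCc2ccccc2)cc(OCc2ccccc2)c(CB2OC(C)(C)C(C)(C)O2)c1OCc1ccccc1 | intermediate
8 | 4-hydroxy-3,6-dimethyl-2H-pyran-2-one | Cc1cc(O)c(C)c(=O)o1 | starting material
9 | 4-methoxy-3,6-dimethyl-2H-pyran-2-one | COc1cc(C)oc(=O)c1C | intermediate
10 | 5-bromo-4-methoxy-3,6-dimethyl-2H-pyran-2-one | COc1c(Br)c(C)oc(=O)c1C | intermediate
11 | 4-methoxy-3,6-dimethyl-5-[[2,4,6-tris(benzyloxy)-3-methylphenyl]methyl]-2H-pyran-2-one | COc1c(Cc2c(OCc3ccccc3)c(C)c(OCc3ccccc3)cc2OCc2ccccc2)c(C)oc(=O)c1C | intermediate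
12 | N-methoxy-N-methylbutanamide | CCCC(=O)N(C)OC | starting material
13 | 6-(lithiomethyl)-4-methoxy-3-methyl-5-[[2,4,6-tris(benzyloxy)-3-methylphenyl]methyl]-2H-pyran-2-one (vinylogous lithium enolate drawn C-lithiated, not isolated) | [Li]Cc1oc(=O)c(C)c(OC)c1Cc1c(OCc2ccccc2)c(C)c(OCc2ccccc2)cc1OCc1ccccc1 | intermediate
14 | 4-methoxy-3-methyl-6-(2-oxopentyl)-5-[[2,4,6-tris(benzyloxy)-3-methylphenyl]methyl]-2H-pyran-2-one | CCCC(=O)Cc1oc(=O)c(C)c(OC)c1Cc1c(OCc2ccccc2)c(C)c(OCc2ccccc2)cc1OCc1ccccc1 | intermediate
15 | methyl (2E)-3-methoxy-2-methyl-5,7-dioxo-4-[[2,4,6-tris(benzyloxy)-3-methylphenyl]methyl]dec-2-enoate (racemic at C4, present as its magnesium enolate, not isolated) | CCCC(=O)CC(=O)C(Cc1c(OCc2ccccc2)c(C)c(OCc2ccccc2)cc1OCc1ccccc1)/C(OC)=C(C)\C(=O)OC | intermediate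
16 | 1-[2,6-dihydroxy-4-methoxy-3-methyl-5-[[2,4,6-tris(benzyloxy)-3-methylphenyl]methyl]phenyl]butan-1-one | CCCC(=O)c1c(O)c(C)c(OC)c(Cc2c(OCc3ccccc3)c(C)c(OCc3ccccc3)cc2OCc2ccccc2)c1O | intermediate
17 | 1-[2,6-dihydroxy-4-methoxy-3-methyl-5-[(2,4,6-trihydroxy-3-methylphenyl)methyl]phenyl]butan-1-one | CCCC(=O)c1c(O)c(C)c(OC)c(Cc2c(O)c(C)c(O)cc2O)c1O | intermediate
18 | pentanoic acid | CCCCC(=O)O | starting material
19 | 1-[3-[(3-butanoyl-2,4-dihydroxy-6-methoxy-5-methylphenyl)methyl]-2,4,6-trihydroxy-5-methylphenyl]pentan-1-one (no stereocentre) | CCCCC(=O)c1c(O)c(C)c(O)c(Cc2c(O)c(C(=O)CCC)c(O)c(C)c2OC)c1O | target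

**Step count and risks**

Total steps: 10 (three to the ring A boronate, two to the bromopyranone, five from the union onward). Longest linear sequence: 8 steps (steps 1, 2, 3, 6, 7, 8, 9, 10).

Steps most likely to fail:

1. Step 8. The ring-opened keto ester may relactonize faster than it undergoes C-acylation, or a diketone oxygen may cyclize onto the methoxy-bearing carbon and divert material to a 4-pyranone. The fallback builds ring B from an intact arene instead of by recyclization. It sets out from 1 and 7 and returns at 16. Friedel–Crafts butanoylation of 1 (butanoic acid, BF3·OEt2) should give 1-(2,4,6-trihydroxy-3-methylphenyl)butan-1-one F1. Selective methylation of the para hydroxyl, the one not hydrogen-bonded to the ketone (Me2SO4, one equivalent, K2CO3, acetone), should give 1-(2,6-dihydroxy-4-methoxy-3-methylphenyl)butan-1-one F2. Bromination of the last free ring carbon (NBS, MeCN, 0 °C) should give 1-(3-bromo-2,6-dihydroxy-4-methoxy-5-methylphenyl)butan-1-one F3. Suzuki–Miyaura coupling of F3 with benzylboronate 7 (Pd(OAc)2, SPhos, K3PO4) then returns to 16.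

2. Step 6. Transmetalation of the doubly ortho-substituted benzylboronate onto a hindered alkenylpalladium may be slower than protodeboronation. The fallback makes the same bond by carbonyl addition and deoxygenation. It sets out from 2 and 10 and returns at 11. Vilsmeier–Haack formylation of 2 (POCl3, DMF) should give 2,4,6-tris(benzyloxy)-3-methylbenzaldehyde F4. Nozaki–Hiyama–Kishi addition of bromide 10 to F4 (CrCl2, catalytic NiCl2, DMF), which tolerates the lactone, should give racemic 5-[hydroxy[2,4,6-tris(benzyloxy)-3-methylphenyl]methyl]-4-methoxy-3,6-dimethyl-2H-pyran-2-one F5. Ionic hydrogenation of this readily ionized carbinol (Et3SiH, CF3CO2H, CH2Cl2, 0 °C) then returns to 11.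

3. Step 10. Acid-promoted ipso protonation of the very electron-rich ring A may cleave or scramble the methylene bridge before acylation, and O-acylation of phenols may compete. The fallback uses a nitrilium electrophile at low temperature. It sets out from 17 and returns at 19. Houben–Hoesch reaction of 17 with pentanenitrile (ZnCl2, HCl gas, Et2O, 0 °C) should give 1-[3-[(3-butanoyl-2,4-dihydroxy-6-methoxy-5-methylphenyl)methyl]-2,4,6-trihydroxy-5-methylphenyl]pentan-1-imine hydrochloride F6. This iminium salt deactivates ring A as soon as it forms, and hydrolysis in warm water gives 19.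

**Further compounds**

F1 | step 8 | 1-(2,4,6-trihydroxy-3-methylphenyl)butan-1-one | CCCC(=O)c1c(O)cc(O)c(C)c1O
F2 | step 8 | 1-(2,6-dihydroxy-4-methoxy-3-methylphenyl)butan-1-one | CCCC(=O)c1c(O)cc(OC)c(C)c1O
F3 | step 8 | 1-(3-bromo-2,6-dihydroxy-4-methoxy-5-methylphenyl)butan-1-one | CCCC(=O)c1c(O)c(Br)c(OC)c(C)c1O
F4 | step 6 | 2,4,6-tris(benzyloxy)-3-methylbenzaldehyde | O=Cc1c(OCc2ccccc2)cc(OCc2ccccc2)c(C)c1OCc1ccccc1
F5 | step 6 | 5-[hydroxy[2,4,6-tris(benzyloxy)-3-methylphenyl]methyl]-4-methoxy-3,6-dimethyl-2H-pyran-2-one (racemic) | COc1c(C(O)c2c(OCc3ccccc3)c(C)c(OCc3ccccc3)cc2OCc2ccccc2)c(C)oc(=O)c1C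
F6 | step 10 | 1-[3-[(3-butanoyl-2,4-dihydroxy-6-methoxy-5-methylphenyl)methyl]-2,4,6-trihydroxy-5-methylphenyl]pentan-1-imine hydrochloride | CCCCC(=N)c1c(O)c(C)c(O)c(Cc2c(O)c(C(=O)CCC)c(O)c(C)c2OC)c1O.Cl
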